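Assumption: the SMILES is taken as binding (4α-hydroxymethyl; C4' hydroxyl anti to the oxirane oxygen). The absolute sense of induction of the ferrocenyl diphosphine in step 7 and of the (2R,4R)-pentanediol ketal in step 18 is assigned from steric models, so the mirror-image ligand or diol would be substituted if the sense proved opposite.

Notation: decalin carbons carry drimane numbers (C1–C10; C11 is the methylene on C9; β is the face of the C10 methyl group). Ring E carbons are primed: C1' carbonyl, C2' methyl-bearing, C3', C4' carbinol, C5' bonded to C11, C6'. Ar = 5-methoxy-2-(methoxymethoxy)-4-methylphenyl, whose ring positions 1, 2, 4 and 5 become C5', C4', C2' and C1'.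

## Structural features

The target is a drimane-type trans-decalin (rings A and B) joined through a single methylene, C11, from C9 to C5' of a six-membered epoxyquinol, ring E (2'-methyl-2'-en-1'-one, C4' carbinol, C5'/C6' oxirane). The decalin holds four contiguous stereocentres: quaternary C4 (β-methyl, α-hydroxymethyl), C5 (α-H), quaternary C10 (β-methyl) and C9 (β-C11). It also holds a trisubstituted C7=C8 alkene with a methyl group on C8. Ring E holds three contiguous stereocentres: the cis oxirane at C5'/C6' and the C4' carbinol, whose hydroxyl is anti to the oxirane oxygen and syn to C11. C11 insulates ring E from the decalin, so the decalin cannot be trusted to set the ring E configuration; this, the vicinal C9/C10 pair and the quaternary C4 next to C5 are the real difficulties. The γ-hydroxy-α,β-epoxy enone is sensitive to base and strong acid, C7=C8 can migrate under acid and can capture a free C4' phenol at C8 to form a chroman, and the neopentyl primary alcohol needs cover during enolate chemistry. Ring E is at the oxidation level of a para-hydroquinone, so an arene with differentiated oxygens on C4' and C1' can carry it through the terpenoid chemistry. The key step exploits ring B: C9 bears C11, the adjacent C10 bears a methyl group and C1, and C5 and C8 both derive from carbonyl carbons, which is the pattern left by β-addition and α-alkylation of a 2-methylcyclohex-2-enone with a masked ketone at its C4.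

## Logic of the disconnections

30 ⇒ 29. The C1' carbonyl is drawn back to a cyclic ketal (two C1'–O bonds). The ketal prevents aromatisation of ring E and carries the chiral diol that controls the oxirane. The forward step must hydrolyse it without touching the oxirane, the allylic alcohol or C7=C8.

29 ⇒ 28. The C4'–H bond is cut, returning the carbinol to a ketone. This makes C4' the former phenol carbon. The forward step must deliver hydride 1,2 and on the face of the oxirane oxygen.

28 ⇒ 27. Both C–O bonds of the oxirane are cut, leaving a cross-conjugated dienone. Ring E becomes planar and free of stereocentres. The forward step must choose C5'=C6' over C2'=C3' and one face of the ring.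

27 ⇒ 26 ⇒ 25. The ketal C1'–O bonds are cut back to a para-methoxyphenol. The arene is inert to everything the decalin needs. The forward oxidation must take place at C1' only, which the free hydroxyl on C4' and the methoxy group on C1' ensure.

25 ⇒ 23. Two O–CH2OCH3 bonds are restored on the phenol and on the primary alcohol. The forward cleavage must avoid protic acid, because a free phenol next to C7=C8 would cyclise.

23 ⇒ 22 ⇒ 20 ⇒ 19. The C8–CH3 bond is cut (cross-coupling of an enol triflate) and C8 returns to a ketone and then to its ketal. The alkene position is then fixed by kinetic enolisation towards C7 and not C9.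

19 ⇒ 17 ⇒ 16. A carbonyl is put back on C3 and the ether O–C bond is cut. The C3 ketone is what allows C4 to be alkylated; the forward deoxygenation must not trigger retro-aldol loss of formaldehyde, so the alcohol is protected first.

16 ⇒ 14. The C4–CH2OH bond and the C5–H bond are cut. One operation on a conjugated enone sets C4 and C5. It must give the trans ring fusion and attack on the α face of C4.

14 ⇒ 13. The C4=C5 bond is cut (aldol condensation), opening ring A to a 1,5-diketone.

13 ⇒ 3 + 10 + 11. The C9–C11 and C1–C10 bonds are cut. Three simple pieces then supply ring B, four carbons of ring A and the whole arene. The forward step must control C9 absolutely and C10 relative to C9.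

3 ⇒ 2 ⇒ 1. Two C–H bonds are removed and the ketal is drawn back to a para-methoxyphenol. The hydrogenation must spare the methyl-bearing alkene.

10 ⇒ 9 ⇒ 8 ⇒ 5 ⇒ 4. The C–Mg and C–Cl bonds, the aryl–CH2OH bond and the acetal O–C bond are cut in turn. The metalation must occur ortho to the acetal oxygen on the unhindered side.

## Other disconnections considered

Alternative 1: The cut is the bond from C4 to its hydroxymethyl carbon. In the forward sense the (bromomethyl)dimethylsilyl ether A1 of a 3α-allylic alcohol on a Δ4-octalin, with C9 as a dioxolane, is treated with Bu3SnH and a radical initiator. The silylmethyl radical closes 5-exo on C4 and the C5 radical takes hydrogen, giving the cis-fused siloxane A2; oxidation of the C–Si bonds (Tamao oxidation) then reveals the hydroxymethyl group.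
- In its favour: the C4 configuration follows from the C3–O configuration by intramolecular delivery, the conditions are neutral, and the bicyclic core can come from a proline-catalysed Robinson annulation. On absolute stereocontrol this alternative is the better of the two.
- Against it: the radical must attack the fully substituted C4 of a tetrasubstituted alkene, so direct reduction and 6-endo closure compete. It needs the less accessible axial 3α alcohol, and the ring fusion rests on hydrogen transfer to a tertiary radical.
- Comparison: A2 contains no C8 substituent, no C11 and no arene, and these would have to be built on a neopentyl C9 carbonyl next to the quaternary C10. Both plans must remove a C3 oxygen, so they are equal there. On C4 control the two are equal, each resting on a well-known bias. On step economy the alternative is expected to be clearly longer, because the chosen plan makes C9–C11 at the outset.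

Alternative 2: The cut is the C2'=C3' bond of ring E. In the forward sense the open-chain epoxy alcohol A3 (isopropenyl ketone on C1', vinyl group on C4') is closed by the ruthenium alkylidene (H2IMes)Cl2Ru=CH(C6H4-2-OiPr) to the silyl ether A4, which is desilylated.
- In its favour: the three ring E stereocentres are made in an open chain, where titanium tartrate epoxidation and carbonyl addition offer reagent control. No dearomatisation, no choice between two enone double bonds and no ketone reduction of uncertain face are involved. On relative stereocontrol in ring E this alternative is the better.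
- Against it: the metathesis must engage an electron-poor 1,1-disubstituted alkene to form a trisubstituted enone. The free allylic alcohol may isomerise through a ruthenium hydride. A3 also requires a complete drimane unit to be joined at C11 to a tetrasubstituted oxirane carbon, so the hardest bond is moved to a late, precious intermediate.
- Comparison: the decalin still has to be made de novo because of the C4 hydroxymethyl group, so nothing is saved there. The ring-closing mechanism is as well understood as the epoxidation of the chosen plan. The ring E sequence on the full skeleton is expected to be longer than the five steps used here, so on step economy the alternative is expected to be inferior.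

Alternative 3: The cuts are C3–C4 and C5–C10. In the forward sense Me2AlCl activates the enal of the open-chain tetraene A5 and the C10=C1–C2=C3 diene adds across C4=C5, closing rings A and B at once to the trans-fused diene aldehyde A6. Reduction of the formyl group and selective hydrogenation of C1=C2 follow.
- In its favour: two rings, two bonds and three stereocentres arise in one step. C4 arrives at the aldehyde level, so there is no C3 oxygen to remove and no dissolving metal, and C7=C8 with its methyl group is already present. On step and redox economy this alternative is the better.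
- Against it: the cycloaddition creates two quaternary carbons (C4, C10) from a trisubstituted dienophile and a fully substituted diene terminus. Facial selectivity and the trans fusion rest on the single stereocentre C9, which is doubly allylic and exposed to the Lewis acid. A5 needs three stereodefined alkenes, including a (Z)-trisubstituted one.
- Comparison: if the cycloaddition behaves, this is the shortest route to the decalin. Its stereochemical outcome is less predictable than the stepwise sequence chosen here, which sets C9 by catalyst, C10 by anti alkylation and C4/C5 by a dissolving-metal reduction with a known bias. The ring E endgame would be the same in both plans.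

Key step: step 7

## Route

Step 1
Reactants: 1 4-methoxy-2-methylphenol
Product: 2 4,4-dimethoxy-2-methylcyclohexa-2,5-dien-1-one
Conditions: PhI(OAc)2, MeOH, 0 °C
Reagents that add atoms: methanol CO
Why: Oxidative dearomatisation of a para-methoxyphenol by the trivalent iodine reagent; methanol adds at the methoxy-bearing para carbon to give the quinone monoketal.

Step 2
Reactants: 2 4,4-dimethoxy-2-methylcyclohexa-2,5-dien-1-one
Product: 3 4,4-dimethoxy-2-methylcyclohex-2-en-1-one
Conditions: H2 (1 atm), RhCl(PPh3)3 (5 mol %), benzene, rt
Reagents that add atoms: none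
Why: Homogeneous hydrogenation with RhCl(PPh3)3 discriminates by substitution, so the disubstituted C5=C6 alkene should be saturated and the methyl-bearing enone kept; the neutral medium avoids loss of methanol and rearomatisation.

Step 3
Reactants: 4 4-methoxy-3-methylphenol
Product: 5 1-methoxy-4-(methoxymethoxy)-2-methylbenzene
Conditions: MeOCH2Cl, iPr2NEt, CH2Cl2, 0 °C → rt
Reagents that add atoms: chloromethyl methyl ether COCCl
Why: O-alkylation of the phenol to the methoxymethyl acetal, which differentiates the two ring oxygens and later directs metalation.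

Step 4
Reactants: 5 1-methoxy-4-(methoxymethoxy)-2-methylbenzene
Product: 8 [5-methoxy-2-(methoxymethoxy)-4-methylphenyl]methanol, via aryllithium 6 (not isolated), via aldehyde 7 (not isolated)
Conditions: n-BuLi, TMEDA, Et2O, 0 °C; DMF, −78 → 0 °C; then MeOH, NaBH4, 0 °C
Reagents that add atoms: N,N-dimethylformamide CN(C)C=O
Why: Directed ortho-metalation at the unhindered position next to the acetal oxygen (the stronger director), formylation of the aryllithium and borohydride reduction of the aldehyde in the same flask.

Step 5
Reactants: 8 [5-methoxy-2-(methoxymethoxy)-4-methylphenyl]methanol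
Product: 9 1-(chloromethyl)-5-methoxy-2-(methoxymethoxy)-4-methylbenzene
Conditions: MeSO2Cl, Et3N, CH2Cl2, 0 °C → rt
Reagents that add atoms: methanesulfonyl chloride CS(=O)(=O)Cl
Why: The mesylate of this electron-rich benzylic alcohol is displaced in the flask by chloride, and the basic medium keeps the acetal intact.

Step 6
Reactants: 9 1-(chloromethyl)-5-methoxy-2-(methoxymethoxy)-4-methylbenzene
Product: 10 [5-methoxy-2-(methoxymethoxy)-4-methylphenyl]methylmagnesium chloride (Et2O solution)
Conditions: Mg turnings (activated with BrCH2CH2Br), Et2O, 0 °C, slow addition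
Reagents that add atoms: magnesium [Mg]
Why: Magnesium insertion into the benzylic C–Cl bond; excess metal, dilution and slow addition suppress Wurtz coupling, and the ortho acetal oxygen stabilises the reagent by chelation.

Step 7
Reactants: 3 4,4-dimethoxy-2-methylcyclohex-2-en-1-one; 10 [5-methoxy-2-(methoxymethoxy)-4-methylphenyl]methylmagnesium chloride; 11 pent-1-en-3-one (ethyl vinyl ketone)
Product: 13 (2R,3R)-3-(ArCH2)-4,4-dimethoxy-2-methyl-2-(3-oxopentyl)cyclohexan-1-one, via chloromagnesium enolate 12 (not isolated)
Conditions: CuBr·SMe2 (5 mol %), (R)-1-[(SP)-2-(diphenylphosphino)ferrocenyl]ethyldicyclohexylphosphine (6 mol %), t-BuOMe, −78 °C, slow addition of 10; then 11, −78 → −40 °C; aq. NH4Cl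
Reagents that add atoms: none
Why: Transmetalation of 10 to the diphosphine-bound monovalent copper gives a benzylcopper species that forms a π-complex with 3 and adds at C9 (trivalent copper); reductive elimination makes C9–C11 and leaves the chloromagnesium C5–C10 enolate 12 as a single regioisomer. The closest known reaction type is the copper-catalysed enantioselective conjugate addition of Grignard reagents to cyclohexenones with ferrocenyl diphosphines, followed by Michael capture of the metal enolate by a vinyl ketone (first half of a Robinson annulation). No ring closes. C9 is set by the chiral catalyst, which selects the enone face, since the achiral ketal exerts no bias. C10 is set by the substrate: in 12 the C9 arylmethyl group stands pseudoaxial to escape allylic strain with the C10 methyl group, so 11 is taken up at C10 on the opposite face and C1 ends trans to C11. The step needs 1,4- over 1,2-addition, which slow addition of 10 to the catalyst at −78 °C and the inductively activating ketal next to C9 should secure. It needs bond formation at C10 without enolate equilibration, which holds because 12 is formed regiospecifically and C6 is not deprotonated at this temperature. It also needs a single Michael addition, which the quench at −40 °C, before the product enolate can add to more 11, should ensure.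

Step 8
Reactants: 13 (2R,3R)-3-(ArCH2)-4,4-dimethoxy-2-methyl-2-(3-oxopentyl)cyclohexan-1-one
Product: 14 (4aR,5R)-5-(ArCH2)-6,6-dimethoxy-1,4a-dimethyl-4,4a,5,6,7,8-hexahydronaphthalen-2(3H)-one
Conditions: KOH, MeOH, 60 °C
Reagents that add atoms: none
Why: Intramolecular aldol condensation (second half of a Robinson annulation): the C4 enolate of the ethyl ketone attacks the C5 ketone and dehydration gives the C4=C5 enone; C9 and C10 carry no acidic hydrogen and cannot epimerise.

Step 9
Reactants: 14 (4aR,5R)-5-(ArCH2)-6,6-dimethoxy-1,4a-dimethyl-4,4a,5,6,7,8-hexahydronaphthalen-2(3H)-one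
Product: 16 9β-(ArCH2)-4α-(hydroxymethyl)-8,8-dimethoxy-4β,10β-dimethyl-5α-decalin-3-one, via lithium enolate 15 (not isolated)
Conditions: Li (2.2 equiv), NH3/THF, t-BuOH (1 equiv), −78 °C; NH3 removed; CH2O (gas), THF, −78 °C; aq. NH4Cl
Reagents that add atoms: formaldehyde C=O
Why: Dissolving-metal reduction gives the C3–C4 lithium enolate 15 with C5 protonated on the α face (trans-decalin); its aldol reaction with monomeric formaldehyde occurs on the α face of C4, away from the axial C10 methyl group, so the hydroxymethyl group becomes 4α (reductive hydroxymethylation).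

Step 10
Reactants: 16 9β-(ArCH2)-4α-(hydroxymethyl)-8,8-dimethoxy-4β,10β-dimethyl-5α-decalin-3-one
Product: 17 methoxymethyl ether of 16
Conditions: MeOCH2Cl, iPr2NEt, CH2Cl2, rt
Reagents that add atoms: chloromethyl methyl ether COCCl
Why: Acetal protection of the neopentyl alcohol under amine base, which blocks retro-aldol loss of formaldehyde in the next step and covers the hydroxyl during triflation.

Step 11
Reactants: 17 methoxymethyl ether of 16
Product: 19 9β-(ArCH2)-8,8-dimethoxy-4α-(methoxymethoxymethyl)-4β,10β-dimethyl-5α-decalin, via hydrazone 18 (not isolated)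
Conditions: N2H4·H2O, KOH, diethylene glycol, 130 → 200 °C
Reagents that add atoms: none
Why: Wolff–Kishner reduction (Huang-Minlon procedure) of the C3 ketone, a reaction that works on 3-oxo-4,4-disubstituted terpenoids; both acetals, the ketal and the aryl methyl ether are stable to hot base, and C4 has no hydrogen to lose.

Step 12
Reactants: 19 9β-(ArCH2)-8,8-dimethoxy-4α-(methoxymethoxymethyl)-4β,10β-dimethyl-5α-decalin
Product: 20 9β-(ArCH2)-4α-(methoxymethoxymethyl)-4β,10β-dimethyl-5α-decalin-8-one
Conditions: AcOH/THF/H2O (3:1:1), rt
Reagents that add atoms: water O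
Why: Mild hydrolysis of the dimethyl ketal, which ionises far more readily than the methoxymethyl ethers; the C9 substituent is equatorial and therefore configurationally stable next to the new ketone.

Step 13
Reactants: 20 9β-(ArCH2)-4α-(methoxymethoxymethyl)-4β,10β-dimethyl-5α-decalin-8-one
Product: 22 Δ7-en-8-yl trifluoromethanesulfonate of 20, via potassium enolate 21 (not isolated)
Conditions: KN(SiMe3)2, THF, −78 °C; PhNTf2, −78 → 0 °C
Reagents that add atoms: N-phenylbis(trifluoromethanesulfonimide) O=S(=O)(N(c1ccccc1)S(=O)(=O)C(F)(F)F)C(F)(F)F
Why: Kinetic deprotonation by the bulky amide takes a C7 hydrogen and not the hindered tertiary C9 hydrogen, and O-sulfonylation fixes the C7=C8 position.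

Step 14
Reactants: 22 Δ7-en-8-yl trifluoromethanesulfonate of 20
Product: 23 9β-(ArCH2)-4α-(methoxymethoxymethyl)-4β,8,10β-trimethyl-5α-octal-7-ene
Conditions: Fe(acac)3 (10 mol %), MeMgBr, THF/NMP, −30 → 0 °C
Reagents that add atoms: methylmagnesium bromide C[Mg]Br
Why: Iron-catalysed cross-coupling of an alkenyl triflate with a methyl Grignard reagent, a fast reaction at low temperature that tolerates ethers and acetals and retains the alkene position.

Step 15
Reactants: 23 9β-(ArCH2)-4α-(methoxymethoxymethyl)-4β,8,10β-trimethyl-5α-octal-7-ene
Product: 25 2-{[4α-(hydroxymethyl)-4β,8,10β-trimethyl-5α-octal-7-en-9β-yl]methyl}-4-methoxy-5-methylphenol, via bis(bromomethyl) ether 24 (not isolated)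
Conditions: Me2BBr, CH2Cl2, −78 °C; then THF/sat. aq. NaHCO3
Reagents that add atoms: none
Why: The bromoborane cleaves both methoxymethyl ethers at −78 °C to bromomethyl ethers, which are hydrolysed in the basic quench, so the phenol is never exposed to protic acid beside C7=C8 (no alkene migration or chroman formation); the aryl methyl ether is inert at this temperature.

Step 16
Reactants: 25 2-{[4α-(hydroxymethyl)-4β,8,10β-trimethyl-5α-octal-7-en-9β-yl]methyl}-4-methoxy-5-methylphenol
Product: 26 dienone dimethyl ketal (C4' ketone; C1' dimethoxy; C5'=C6' and C2'=C3')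
Conditions: PhI(OAc)2, NaHCO3, MeOH, 0 °C
Reagents that add atoms: methanol CO
Why: Oxidative dearomatisation as in step 1; the free hydroxyl on C4' and the methoxy group on C1' fix the regiochemistry, and the alkene and primary alcohol are not attacked by the trivalent iodine reagent under these conditions.

Step 17
Reactants: 26 dienone dimethyl ketal
Product: 27 dienone (4R,6R)-4,6-dimethyl-1,3-dioxane ketal
Conditions: (2R,4R)-pentane-2,4-diol, PPTS, benzene, 4 Å MS, 70 °C
Reagents that add atoms: (2R,4R)-pentane-2,4-diol C[C@@H](O)C[C@@H](C)O
Why: Acid-catalysed transketalisation, driven by ring formation and removal of methanol; the diol is C2-symmetric, so the spiro carbon C1' is not a stereocentre and a single compound results.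

Step 18
Reactants: 27 dienone (4R,6R)-4,6-dimethyl-1,3-dioxane ketal
Product: 28 C5'/C6' epoxy enone dioxane ketal
Conditions: Ph3COOH, KN(SiMe3)2, THF, −35 °C
Reagents that add atoms: trityl hydroperoxide OOC(c1ccccc1)(c1ccccc1)c1ccccc1
Why: Nucleophilic (Weitz–Scheffer) epoxidation: the bulky peroxide anion adds to C6', the only hydrogen-bearing β-carbon of the cross-conjugated dienone, and closes on C5'; in the preferred dioxane chair C6' is axial and the syn-axial methyl group of the auxiliary screens one face, so the oxirane should form on the face required.

Step 19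
Reactants: 28 C5'/C6' epoxy enone dioxane ketal
Product: 29 C4' alcohol of 28 (hydroxyl anti to the oxirane oxygen)
Conditions: NaBH4, CeCl3·7H2O, MeOH, −78 °C
Reagents that add atoms: none
Why: Luche 1,2-reduction of the enone carbonyl; borohydride reduction of cyclic α,β-epoxy ketones is expected to favour the trans epoxy alcohol, and the C11 methylene on C5' screens the other face, so hydride should enter syn to the oxirane oxygen.

Step 20
Reactants: 29 C4' alcohol of 28
Product: 30 epoxyphomalin B (target)
Conditions: 48% aq. HF, MeCN, 0 °C → rt
Reagents that add atoms: water O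
Why: Hydrolysis of the allylic ketal by a weak acid that spares the oxirane, the allylic alcohol and C7=C8; the C1' enone appears and the auxiliary diol is released.

## Compound list

1 | 4-methoxy-2-methylphenol | COc1ccc(O)c(C)c1 | starting material
2 | 4,4-dimethoxy-2-methylcyclohexa-2,5-dien-1-one | CC1=CC(OC)(OC)C=CC1=O | intermediate
3 | 4,4-dimethoxy-2-methylcyclohex-2-en-1-one | CC1=CC(OC)(OC)CCC1=O | intermediate
4 | 4-methoxy-3-methylphenol | COc1ccc(O)cc1C | starting material
5 | 1-methoxy-4-(methoxymethoxy)-2-methylbenzene | COCOc1ccc(OC)c(C)c1 | intermediate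
6 | [5-methoxy-2-(methoxymethoxy)-4-methylphenyl]lithium (forms in the flask of step 4) | [Li]c1cc(OC)c(C)cc1OCOC | intermediate
7 | 5-methoxy-2-(methoxymethoxy)-4-methylbenzaldehyde (forms in the flask of step 4) | O=Cc1cc(OC)c(C)cc1OCOC | intermediate
8 | [5-methoxy-2-(methoxymethoxy)-4-methylphenyl]methanol | OCc1cc(OC)c(C)cc1OCOC | intermediate
9 | 1-(chloromethyl)-5-methoxy-2-(methoxymethoxy)-4-methylbenzene | ClCc1cc(OC)c(C)cc1OCOC | intermediate
10 | [5-methoxy-2-(methoxymethoxy)-4-methylphenyl]methylmagnesium chloride | COCOc1cc(C)c(OC)cc1C[Mg]Cl | intermediate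
11 | pent-1-en-3-one (ethyl vinyl ketone) | CCC(=O)C=C | starting material
12 | chloromagnesium (3R)-3-(ArCH2)-4,4-dimethoxy-2-methylcyclohex-1-en-1-olate (forms in the flask of step 7) | Cl[Mg]OC1=C(C)[C@@H](Cc2cc(OC)c(C)cc2OCOC)C(OC)(OC)CC1 | intermediate
13 | (2R,3R)-3-{[5-methoxy-2-(methoxymethoxy)-4-methylphenyl]methyl}-4,4-dimethoxy-2-methyl-2-(3-oxopentyl)cyclohexan-1-one | CCC(=O)CC[C@]1(C)[C@@H](Cc2cc(OC)c(C)cc2OCOC)C(OC)(OC)CCC1=O | intermediate
14 | (4aR,5R)-5-(ArCH2)-6,6-dimethoxy-1,4a-dimethyl-4,4a,5,6,7,8-hexahydronaphthalen-2(3H)-one (drimane: Δ4-3-one, 9β-CH2Ar, 10β-CH3) | CC1=C2CCC(OC)(OC)[C@H](Cc3cc(OC)c(C)cc3OCOC)[C@@]2(C)CCC1=O | intermediate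
15 | lithium C3–C4 enolate of the 5α-H trans-decalin-3-one (forms in the flask of step 9) | [Li]OC1=C(C)[C@@H]2CCC(OC)(OC)[C@H](Cc3cc(OC)c(C)cc3OCOC)[C@@]2(C)CC1 | intermediate
16 | 9β-(ArCH2)-4α-(hydroxymethyl)-8,8-dimethoxy-4β,10β-dimethyl-5α-decalin-3-one | O=C1CC[C@]2(C)[C@@H](Cc3cc(OC)c(C)cc3OCOC)C(OC)(OC)CC[C@H]2[C@]1(C)CO | intermediate
17 | methoxymethyl ether of 16 | O=C1CC[C@]2(C)[C@@H](Cc3cc(OC)c(C)cc3OCOC)C(OC)(OC)CC[C@H]2[C@]1(C)COCOC | intermediate
18 | C3 hydrazone of 17 (forms in the flask of step 11) | NN=C1CC[C@]2(C)[C@@H](Cc3cc(OC)c(C)cc3OCOC)C(OC)(OC)CC[C@H]2[C@]1(C)COCOC | intermediate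
19 | 9β-(ArCH2)-8,8-dimethoxy-4α-(methoxymethoxymethyl)-4β,10β-dimethyl-5α-decalin | C1CC[C@]2(C)[C@@H](Cc3cc(OC)c(C)cc3OCOC)C(OC)(OC)CC[C@H]2[C@]1(C)COCOC | intermediate
20 | 9β-(ArCH2)-4α-(methoxymethoxymethyl)-4β,10β-dimethyl-5α-decalin-8-one | C1CC[C@]2(C)[C@@H](Cc3cc(OC)c(C)cc3OCOC)C(=O)CC[C@H]2[C@]1(C)COCOC | intermediate
21 | potassium C7–C8 enolate of 20 (forms in the flask of step 13) | C1CC[C@]2(C)[C@@H](Cc3cc(OC)c(C)cc3OCOC)C(O[K])=CC[C@H]2[C@]1(C)COCOC | intermediate
22 | Δ7-en-8-yl trifluoromethanesulfonate of 20 | C1CC[C@]2(C)[C@@H](Cc3cc(OC)c(C)cc3OCOC)C(OS(=O)(=O)C(F)(F)F)=CC[C@H]2[C@]1(C)COCOC | intermediate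
23 | 9β-(ArCH2)-4α-(methoxymethoxymethyl)-4β,8,10β-trimethyl-5α-octal-7-ene | C1CC[C@]2(C)[C@@H](Cc3cc(OC)c(C)cc3OCOC)C(C)=CC[C@H]2[C@]1(C)COCOC | intermediate
24 | bis(bromomethyl) ether of 25, on the phenol and primary alcohol oxygens (forms in the flask of step 15) | C1CC[C@]2(C)[C@@H](Cc3cc(OC)c(C)cc3OCBr)C(C)=CC[C@H]2[C@]1(C)COCBr | intermediate
25 | 2-{[4α-(hydroxymethyl)-4β,8,10β-trimethyl-5α-octal-7-en-9β-yl]methyl}-4-methoxy-5-methylphenol | C1CC[C@]2(C)[C@@H](Cc3cc(OC)c(C)cc3O)C(C)=CC[C@H]2[C@]1(C)CO | intermediate
26 | 2-(drimanylmethyl)-4,4-dimethoxy-5-methylcyclohexa-2,5-dien-1-one (C4' ketone, C1' dimethyl ketal) | C1CC[C@]2(C)[C@@H](CC3=CC(OC)(OC)C(C)=CC3=O)C(C)=CC[C@H]2[C@]1(C)CO | intermediate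
27 | spiro (4R,6R)-4,6-dimethyl-1,3-dioxane ketal of the dienone 26 | C1CC[C@]2(C)[C@@H](CC3=CC4(O[C@H](C)C[C@@H](C)O4)C(C)=CC3=O)C(C)=CC[C@H]2[C@]1(C)CO | intermediate
28 | C5'/C6' epoxide of 27 (oxirane anti to C11; C4' ketone) | CC1=CC(=O)[C@]2(C[C@H]3C(C)=CC[C@H]4[C@](C)(CO)CCC[C@]34C)O[C@@H]2C15O[C@H](C)C[C@@H](C)O5 | intermediate
29 | C4' alcohol of 28 (hydroxyl anti to the oxirane oxygen) | CC1=C[C@@H](O)[C@]2(C[C@H]3C(C)=CC[C@H]4[C@](C)(CO)CCC[C@]34C)O[C@@H]2C15O[C@H](C)C[C@@H](C)O5 | intermediate
30 | epoxyphomalin B | CC1=C[C@@H](O)[C@]2(C[C@H]3C(C)=CC[C@H]4[C@](C)(CO)CCC[C@]34C)O[C@@H]2C1=O | target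

## Step count and least certain steps

Total: 20 steps. Longest linear sequence: 18 steps (4 → 30, steps 3 to 20); the enone branch (1 → 3) adds 2 steps.

Step 7 (key step). The most likely failures are uncatalysed 1,2-addition or low enantioselection, because C9 is flanked by the ketal and the α-methyl group and a benzyl group is a poor transfer partner. The second bond may also fail through proton transfer to the hindered enolate and polymerisation of 11. The fallback sets out from 3 and 10 and returns at 14. The enolate 12 is silylated in the flask (Me3SiCl, Et3N) and the trimethylsilyl enol ether F1 is isolated. MeLi in THF then regenerates a lithium enolate free of proton sources, and 2-(trimethylsilyl)pent-1-en-3-one, which cannot polymerise and gives a stabilised adduct anion, is added at −78 °C to give the α-silyl diketone F2. KOH in MeOH removes silicon and closes ring A to 14.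

Step 19. Hydride delivery anti to the oxirane oxygen, giving the syn epoxy alcohol, is the main risk, since the facial preference of this flat, ketal-bearing ring is not secured by a rigid element.

Step 18. Poor or reversed facial selection by the auxiliary, or sluggish attack at C6' next to the spiro ketal, would erode the diastereomeric purity of ring E. The fallback sets out from 26 and returns at 30. The dimethyl ketal itself is epoxidised under phase transfer with a cinchona-derived quaternary ammonium salt (N-benzylcinchonidinium or N-benzylcinchoninium chloride, whichever pseudoenantiomer gives the drawn oxirane configuration; t-BuOOH, NaOH, toluene) to the epoxy enone dimethyl ketal F4. Its ring E diastereomer is separable because the decalin is enantiopure. Luche reduction gives the alcohol F5, and oxalic acid in wet THF gives 30.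

Step 9. Protonation of the enolate in place of hydroxymethylation, polymerisation of formaldehyde by residual amide base and partial reduction of the arene by excess metal are the likely losses. The fallback sets out from 14 and returns at 16. The same reduction is quenched with Me3SiCl/Et3N to give the trimethylsilyl enol ether F3, which is purified. MeLi in THF liberates the ammonia-free lithium enolate, which is treated at −78 °C with anhydrous monomeric formaldehyde to give 16.

## Further compounds

F1 | step 7 | {[(3R)-3-(ArCH2)-4,4-dimethoxy-2-methylcyclohex-1-en-1-yl]oxy}trimethylsilane | CC1=C(O[Si](C)(C)C)CCC(OC)(OC)[C@@H]1Cc2cc(OC)c(C)cc2OCOC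
F2 | step 7 | (2R,3R)-3-(ArCH2)-4,4-dimethoxy-2-methyl-2-[3-oxo-2-(trimethylsilyl)pentyl]cyclohexan-1-one (both epimers at the silyl-bearing carbon) | CCC(=O)C([Si](C)(C)C)C[C@]1(C)[C@@H](Cc2cc(OC)c(C)cc2OCOC)C(OC)(OC)CCC1=O
F3 | step 9 | trimethylsilyl C3–C4 enol ether of the 5α-H trans-decalin-3-one | C[Si](C)(C)OC1=C(C)[C@@H]2CCC(OC)(OC)[C@H](Cc3cc(OC)c(C)cc3OCOC)[C@@]2(C)CC1
F4 | step 18 | C5'/C6' epoxide of 26 (dimethyl ketal) | CC1=CC(=O)[C@]2(C[C@H]3C(C)=CC[C@H]4[C@](C)(CO)CCC[C@]34C)O[C@@H]2C1(OC)OC
F5 | step 18 | C4' alcohol of F4 (hydroxyl anti to the oxirane oxygen) | CC1=C[C@@H](O)[C@]2(C[C@H]3C(C)=CC[C@H]4[C@](C)(CO)CCC[C@]34C)O[C@@H]2C1(OC)OC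
A1 | alternative 1 | (bromomethyl)dimethylsilyl ether of 9,9-(ethylenedioxy)-4,10β-dimethyl-Δ4-octalin-3α-ol | BrC[Si](C)(C)O[C@@H]1CC[C@@]2(C)C(=C1C)CCCC23OCCO3
A2 | alternative 1 | cis-fused cyclic siloxane on the trans-decalin C9 ketal | C[Si]1(C)C[C@]2(C)[C@H](O1)CC[C@@]3(C)[C@H]2CCCC34OCCO4
A3 | alternative 2 | open-chain epoxy alcohol (isopropenyl ketone on C1', vinyl carbinol at C4', silyl ether on the primary alcohol) | C=C(C)C(=O)[C@H]1O[C@@]1(C[C@H]2C(C)=CC[C@H]3[C@](C)(CO[Si](C)(C)C(C)(C)C)CCC[C@]23C)[C@H](O)C=C
A4 | alternative 2 | tert-butyldimethylsilyl ether of the target | CC1=C[C@@H](O)[C@]2(C[C@H]3C(C)=CC[C@H]4[C@](C)(CO[Si](C)(C)C(C)(C)C)CCC[C@]34C)O[C@@H]2C1=O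
A5 | alternative 3 | open-chain tetraene aldehyde ((E)-enal, (Z)-C7=C8, (E)-C10=C1 diene, aryl pivalate) | O=C/C(C)=C/C/C=C(C)\[C@H](Cc1cc(OC)c(C)cc1OC(=O)C(C)(C)C)/C(C)=C/C=C
A6 | alternative 3 | trans-fused diene aldehyde (C1=C2 and C7=C8, formyl on C4) | COc1cc(C[C@H]2C(C)=CC[C@H]3[C@](C)(C=O)CC=C[C@]23C)c(OC(=O)C(C)(C)C)cc1C
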